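The runs are simulated for substances that don't exist; the scatter is artificial.

| flask | starting material | second nucleophile | gas | capture agent | remark | time |
|---|---|---|---|---|---|---|
| Monday's | 0.0025 M | 1.3 equiv | 0.63 mM (held) | 1.5 mM | run made earlier |  |
| flask | 0.0050 M | 1.30 equiv | 0.63 mM (held) | 1.50 mM |  | 80 min |

Monday's run (percent of the starting material charged)

| time / min | other capture product / % | target / % |
|---|---|---|
| 1.33 | 30.6 | 61.6 |
| 2.00 | 32.0 | 65.7 |
| 4.00 | 33.2 | 66.8 |
| 6.00 | 32.0 | 66.7 |
| 10.0 | 32.3 | 66.7 |
| 15.0 | 32.8 | 66.0 |

(readings scatter by 0.5 percentage points)

- share of other capture product in other capture product plus target at 6.0 s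
- share of other capture product in other capture product plus target at 80 min

- at the start none of the gas is in solution

1. The constants were hidden from me, so I read one from Monday's run, assuming that at held gas the two products compete for one intermediate and form in the rate ratio (other capture product to target) c(second nucleophile)/λ.

2. Monday's plateau averaged 0.814 mM of other capture product and 1.66 mM of target, and c(second nucleophile) fell from 3.25 mM by the first of these, so I took its mean and obtained the break-even level, the c(second nucleophile) at which both form equally fast (selectivity factor times gas level), as a reading of 5.81 mM.

3. This flask sets its charge of 6.50 mM against that λ, and the same mean rule, with the two products summing to the charge, gave me 2.39 mM of other capture product, a final share of 47.7%.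

4. No gas was in solution at the start, so I put the share at 6.0 s above 52.8%, the share that Monday's λ, a run-long reading, gives at this flask's charge of second nucleophile.

5. The forecast gave 55% (41% to 85%), “very uncertain”, and 25% (23.5% to 28%).

6. The flask gave 68.2% at 6.0 s, above that share, and 49.1% at 80 min, 1.4 percentage points above my reckoning.

    starting material → open intermediate (k = 0.0320 s⁻¹)
    first nucleophile + open intermediate → target (k = 1600 L mol⁻¹ s⁻¹)
    second nucleophile + open intermediate → other capture product (k = 120 L mol⁻¹ s⁻¹)
    gas ⇌ first nucleophile, rate k4*(csat - [first nucleophile]) (kL = 0.210 s⁻¹)
    open intermediate + capture agent → trapped intermediate (k = 5.60 L mol⁻¹ s⁻¹)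

Second nucleophile stood at 62.5% of its charge at 80.0 min; that mean, 5.28 mM, over λ gives a share of 47.6%.

7. With 5.20 equiv of second nucleophile, charge 26.0 mM, λ gives a share of 80.5%; that flask computed 78.7%.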